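**Remark on the chemistry:** compounds 1, 9 and 13 are taken as purchased. The target has no stereocentre, so all SMILES are written without stereodescriptors.

## Analysis of the target

The target is a depside without any stereocentre: ring A and ring B are joined only by an aryl ester between the carboxyl carbon on C1 of ring A and the phenolic oxygen on C4 of ring B, so the problem is one of regiochemistry and chemoselectivity. Ring A is a 2-hydroxy-4-methoxy-6-propylbenzoyl unit and ring B is a 2-methoxy-6-pentylbenzoic acid, so each carbonyl carbon sits between two ortho substituents of a 1,2,3,5-tetrasubstituted ring. Three kinds of oxygen (a chelated free phenol, two methyl ethers and an acylated phenol) and two carboxyl groups (one ester, one free acid) have to be told apart, and the two alkyl chains differ in length. The aryl ester is an activated ester that would not survive saponification or alkoxide, the electron-rich, doubly ortho-substituted acid of ring B can lose CO2 under strong acid or on heating with metal salts, and the ring A phenol is easily oxidised. The difficulty lies in the order of events, because a crowded acyl carbon must be joined to a phenol oxygen and the ring B acid must then be set free without hydrolysis. The strategy rests on one feature of ring B: its C1 carboxyl group has a single ortho C–H bond, at C6, because C2 carries the methoxy group, and C6 is exactly where the pentyl chain belongs. Ring A offers no competing site, since it has no carboxylic acid and both positions next to its ester carbonyl are substituted, so a carboxylate-bound divalent palladium can be delivered to C6–H alone and the pentyl group can be attached to the assembled depside.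

## Retrosynthetic reasoning

**15 to 14.** The last disconnection is the O–benzyl bond on C2 of ring A. The ring A phenol is kept as its benzyl ether through the palladium step, so that no free electron-rich phenol meets a silver oxidant and no phenoxide–carbonyl chelate can bind the catalyst. This costs no step, because the hydrogenolysis that is needed anyway is simply placed after the C–C bond formation. The forward reaction has to cleave one benzylic C–O bond and leave the aryl ester untouched.

**14 to 12 and 13.** The C6–pentyl bond of ring B is cut. It is the only skeletal bond that separates a purchasable ring B pattern from the target, and it lies ortho to the one free carboxyl group. Ring B is then never built, and both crowded carbonyl groups are assembled before the chain that crowds the acid is added. The forward reaction must replace the C6–H bond of acid 12 by the primary alkyl group of 13, which has beta hydrogens, without touching the ester or any other C–H bond.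

**12 to 11.** The carboxyl group of ring B is traced back to a formyl group. A carboxyl ester on ring B would have to be removed in the presence of the depside ester. An aldehyde needs no protecting group, is inert during ester formation, and is oxidised under mildly acidic, non-hydrolytic conditions.

**11 to 8 (through 10) and 9.** The acyl C–O bond of the depside is cut. This joins two pieces of similar size and is the most convergent cut. On the ring B side it leads to the commercial phenol 9, which is acidic and unhindered. The forward reaction must force a nucleophile onto a carbonyl carbon flanked by a benzyloxy and a propyl group, which is why acid 8 is activated as its chloride 10.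

**8 to 7, 6 and 4.** Acid 8 comes from aldehyde 7 by oxidation, the benzyl ether of 7 from phenol 6, and 6 from the dimethyl ether 4. The formyl group is used twice: as the precursor of the carboxyl group, and as the anchor for a chelating Lewis acid that removes only the methyl group on the ortho oxygen. This differentiates the two oxygens of ring A without any statistical protection.

**4 to 2 to 1.** The formyl C–C bond is cut back to the symmetrical arene 2, in which the two positions ortho to the propyl group are equivalent and are the electronically preferred sites of substitution. The aryl–propyl bond of 2 is cut back to the commercial bromide 1, which receives its three-carbon chain by a Kumada-type cross-coupling.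

## Alternatives that were turned down

Alternative 1: Ring B is built from acyclic pieces instead of being bought.
- Disconnection: the C1–C2 and C5–C6 bonds of ring B are cut in a (4+2) sense. This leads to benzyl oct-2-ynoate (A1), which carries the pentyl chain and the carboxyl group, and to 1,1-dimethoxy-3-(trimethylsilyloxy)buta-1,3-diene (A2), which carries both oxygens.
- Forward key step: a thermal Diels–Alder reaction joins the nucleophilic CH2 terminus of A2 to the beta carbon of A1 and the ketene-acetal carbon of A2 to the alpha carbon of A1. Loss of one acetal methoxy group aromatises the adduct, and desilylation leaves benzyl 4-hydroxy-2-methoxy-6-pentylbenzoate (A3). A3 would then be acylated with 10 and both benzyl groups hydrogenolysed.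
- For: the polarised diene fixes the regiochemistry, the 2-methoxy and 4-hydroxy groups emerge already differentiated in A3, and the pentyl position is set by construction. On the certainty of the C6–pentyl bond this alternative is stronger than the chosen route, and its end game is purely classical.
- Against: A1 is a beta-alkyl ynoate with a single activating group and therefore a sluggish dienophile. The temperatures it needs are those at which the electron-rich, hydrolytically fragile A2 decomposes or loses its silyl group. Neither A1 nor A2 is a shelf compound in quantity, so ring B costs about four steps.
- Comparison: the chosen route takes ring B from the bottle as 9 and is about three steps shorter. It also makes the alkyl chain the last variable, so homologues of the target would come from one advanced acid, 12.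

Alternative 2: The depside is cut at the aryl C4–O bond of ring B instead of the acyl C–O bond.
- Disconnection: ring B is traced to tert-butyl 2-methoxy-6-pentylbenzoate (A4), whose C4–H is the only ring C–H without an ortho neighbour. Sterically controlled iridium-catalysed C–H borylation of A4 and hydrolysis of the boronic ester would give [4-(tert-butoxycarbonyl)-3-methoxy-5-pentylphenyl]boronic acid (A5). Ring A becomes 4-methoxy-2-(methoxymethoxy)-6-propylbenzoic acid (A6).
- Forward key step: oxidative coupling of A5 and A6 with Cu(OTf)2 (divalent copper) in air gives tert-butyl 2-methoxy-4-[4-methoxy-2-(methoxymethoxy)-6-propylbenzoyloxy]-6-pentylbenzoate (A7). Acid would then remove the tert-butyl ester and the methoxymethyl ether of A7.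
- For: the C–O bond forms at an unhindered aryl carbon, and the crowded acyl carbon of ring A is never attacked by a nucleophile. On this point the alternative is stronger than the acyl substitution of step 6, and the same bond construction is kept as the fallback for that step. The final deprotection of A7 is non-hydrolytic.
- Against: A4 is a 1,2,3-trisubstituted benzoate that must itself be made in several steps. The boron of A5 sits para to an ester, which slows transfer to copper and favours protodeboronation or oxidation to the phenol. Couplings of this kind usually need one partner in excess, and here both A5 and A6 are advanced. The closing strong-acid treatment of A7 exposes a doubly ortho-substituted, electron-rich benzoic acid to decarboxylation.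
- Comparison: two consecutive metal-mediated steps of moderate reliability and a longer sequence stand against one late metal-catalysed step in the chosen route.

Alternative 3: Ring A is assembled by forming two bonds in one pot.
- Disconnection: the C6–propyl and C1–carboxyl bonds of ring A are cut together. This leads to 1-bromo-2-iodo-3,5-dimethoxybenzene (A8), obtained by iodination of 1, as the source of 3,5-dimethoxybenzyne (A9).
- Forward key step: an excess of propylmagnesium chloride (A10), the Grignard reagent also used in step 1, exchanges the iodine of A8, and the arylmagnesium eliminates to A9. A second equivalent of A10 adds to the aryne carbon of A9 remote from the methoxy group, and carboxylation of the resulting arylmagnesium gives 2,4-dimethoxy-6-propylbenzoic acid (A11).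
- For: A11 is reached in two steps from 1, against two steps to aldehyde 4 and five to acid 8 here. On step economy for ring A this alternative is clearly stronger.
- Against: it solves the easier ring only. A11 still needs selective demethylation and then protection of the phenol in the presence of the acid, which returns most of the steps saved. Iodination of 1 to A8 must discriminate between two activated positions. A10 is a primary alkyl Grignard reagent that can reduce A9 by hydride transfer and can attack the carboxylate once it forms. Ring B with its pentyl chain would still need a construction of its own.
- Comparison: the chosen strategy spends its one uncertain step on ring B, where the real problem lies, and reaches ring A by slower but well-behaved chemistry.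

Key step: step 8

## Route

Step 1
Reactants: 1 1-bromo-3,5-dimethoxybenzene
Product: 2 1,3-dimethoxy-5-propylbenzene
Conditions: n-PrMgCl (1.5 equiv), NiCl2(dppp) (cat.), THF, 0 °C to reflux
Reagents that add atoms: propylmagnesium chloride, CCC[Mg]Cl
Why: Kumada–Tamao–Corriu coupling of an aryl bromide with a primary alkyl Grignard reagent; the chelating diphosphine on nickel favours reductive elimination over beta-hydride elimination, and the methyl ethers are inert.

Step 2
Reactants: 2 1,3-dimethoxy-5-propylbenzene
Product: 4 2,4-dimethoxy-6-propylbenzaldehyde, via iminium chloride 3 (not isolated)
Conditions: POCl3, DMF, 0 °C to 80 °C; then H2O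
Reagents that add atoms: N,N-dimethylformamide, CN(C)C=O; water, O
Why: Vilsmeier–Haack formylation; the chloroiminium electrophile should attack the position activated by one para and one ortho methoxy group (next to the propyl chain), the usual site in 5-alkylresorcinol dimethyl ethers, and hydrolysis of iminium salt 3 releases the aldehyde.

Step 3
Reactants: 4 2,4-dimethoxy-6-propylbenzaldehyde
Product: 6 2-hydroxy-4-methoxy-6-propylbenzaldehyde, via aryloxydichloroborane 5 (not isolated)
Conditions: BCl3 (1.1 equiv), CH2Cl2, −78 °C to 0 °C; then H2O
Reagents that add atoms: none
Why: Chelation-controlled ether cleavage; BCl3 bridges the formyl oxygen and the ortho methoxy oxygen in a six-membered chelate, chloride removes that methyl group only, and hydrolysis of 5 gives the hydrogen-bonded phenol while the para methoxy group stays.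

Step 4
Reactants: 6 2-hydroxy-4-methoxy-6-propylbenzaldehyde
Product: 7 2-(benzyloxy)-4-methoxy-6-propylbenzaldehyde
Conditions: BnBr, K2CO3, DMF, 60 °C
Reagents that add atoms: benzyl bromide, BrCc1ccccc1
Why: Williamson ether synthesis; the phenoxide is the only nucleophile present and gentle warming overcomes its hydrogen bond to the formyl group.

Step 5
Reactants: 7 2-(benzyloxy)-4-methoxy-6-propylbenzaldehyde
Product: 8 2-(benzyloxy)-4-methoxy-6-propylbenzoic acid
Conditions: NaClO2, NaH2PO4, 2-methyl-2-butene, t-BuOH/H2O, rt
Reagents that add atoms: sodium chlorite, [Na+].[O-]Cl=O
Why: Pinnick oxidation; chlorous acid adds to the formyl group and fragments to the acid even at a hindered aldehyde, and the alkene scavenger removes hypochlorous acid before it can chlorinate the electron-rich ring.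

Step 6
Reactants: 8 2-(benzyloxy)-4-methoxy-6-propylbenzoic acid; 9 4-hydroxy-2-methoxybenzaldehyde
Product: 11 4-formyl-3-methoxyphenyl 2-(benzyloxy)-4-methoxy-6-propylbenzoate, via acid chloride 10 (not isolated)
Conditions: (COCl)2, DMF (cat.), CH2Cl2, 0 °C to rt; evaporate; then 9, Et3N, DMAP (cat.), CH2Cl2, 0 °C to rt
Reagents that add atoms: none
Why: Acid chloride formation through the catalytic chloroiminium species, then DMAP-catalysed nucleophilic acyl substitution by the phenoxide of 9; the formyl-bearing phenol is acidic enough to be deprotonated by Et3N, its aldehyde is inert to the acid chloride, and the small, fully activated acyl chloride is what the doubly ortho-substituted carbonyl needs.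

Step 7
Reactants: 11 4-formyl-3-methoxyphenyl 2-(benzyloxy)-4-methoxy-6-propylbenzoate
Product: 12 4-{[2-(benzyloxy)-4-methoxy-6-propylbenzoyl]oxy}-2-methoxybenzoic acid
Conditions: NaClO2, NaH2PO4, 2-methyl-2-butene, t-BuOH/THF/H2O, 0 °C to rt
Reagents that add atoms: sodium chlorite, [Na+].[O-]Cl=O
Why: Pinnick oxidation at pH 3 to 4, where the aryl ester and the benzyl ether are stable; the alkene scavenger protects ring A from chlorination, and no peroxide is present, so a Dakin-type loss of the formyl group cannot occur.

Step 8
Reactants: 12 4-{[2-(benzyloxy)-4-methoxy-6-propylbenzoyl]oxy}-2-methoxybenzoic acid; 13 potassium pentyltrifluoroborate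
Product: 14 4-{[2-(benzyloxy)-4-methoxy-6-propylbenzoyl]oxy}-2-methoxy-6-pentylbenzoic acid
Conditions: Pd(OAc)2 (10 mol %), Ac-Val-OH (20 mol %), Ag2CO3 (2 equiv), Li2CO3 (2 equiv), 1,4-benzoquinone (0.5 equiv), 13 (3 equiv), t-AmylOH, 100 °C; then 1 M HCl
Reagents that add atoms: none
Why: The carboxylate of 12 binds divalent palladium carrying the N-acetyl amino acid ligand, and concerted metalation–deprotonation with the ligand as internal base cleaves the C6–H bond of ring B to give a five-membered palladacycle (Pd, O, carboxyl C, C1, C6). Carbonate-assisted unmasking of 13 lets the pentyl group pass from boron to palladium, and the aryl(pentyl)palladium species, with benzoquinone bound as a pi-acid, should undergo C(sp2)–C(sp3) reductive elimination faster than beta-hydride elimination; Ag2CO3 (monovalent silver) then returns zerovalent palladium to the divalent state. The closest known reaction type is the carboxylate-directed, ligand-accelerated ortho C–H alkylation of benzoic acids with primary alkylboron reagents under Pd(OAc)2 and Ag2CO3, applied here to a benzoic acid that carries an aryl ester. No ring is closed and no stereocentre is formed. The step needs site selectivity, and the substrate secures it: C6 is the only C–H bond ortho to a carboxylate because C2 of ring B holds the methoxy group, ring A has no acid and both positions next to its ester carbonyl are substituted, and the neutral ester and ether oxygens are far weaker directing groups than the anionic carboxylate. A second alkylation is impossible because the product has no ortho C–H left. Chemoselectivity rests on the benzyl ether, which keeps the ring A phenol from binding palladium or being oxidised by the silver salt, and on the two ortho substituents that shield the depside carbonyl from carbonate and from the hindered alcohol solvent; acidification returns the free acid 14.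

Step 9
Reactants: 14 4-{[2-(benzyloxy)-4-methoxy-6-propylbenzoyl]oxy}-2-methoxy-6-pentylbenzoic acid
Product: 15 4-[(2-hydroxy-4-methoxy-6-propylbenzoyl)oxy]-2-methoxy-6-pentylbenzoic acid (CNP0522224.0)
Conditions: H2 (1 atm), 10% Pd/C, EtOAc, rt
Reagents that add atoms: none
Why: Catalytic hydrogenolysis of the benzylic C–O bond; the aryl ester, methyl ethers, carboxylic acid and alkyl chains are inert under these neutral conditions, and the released phenol is stabilised by its hydrogen bond to the ester carbonyl.

## Compound list

1 | 1-bromo-3,5-dimethoxybenzene | COc1cc(Br)cc(OC)c1 | starting material
2 | 1,3-dimethoxy-5-propylbenzene | CCCc1cc(OC)cc(OC)c1 | intermediate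
3 | N-[(2,4-dimethoxy-6-propylphenyl)methylidene]-N-methylmethanaminium chloride | CCCc1cc(OC)cc(OC)c1C=[N+](C)C.[Cl-] | intermediate
4 | 2,4-dimethoxy-6-propylbenzaldehyde | CCCc1cc(OC)cc(OC)c1C=O | intermediate
5 | dichloro(2-formyl-5-methoxy-3-propylphenoxy)borane | CCCc1cc(OC)cc(OB(Cl)Cl)c1C=O | intermediate
6 | 2-hydroxy-4-methoxy-6-propylbenzaldehyde | CCCc1cc(OC)cc(O)c1C=O | intermediate
7 | 2-(benzyloxy)-4-methoxy-6-propylbenzaldehyde | CCCc1cc(OC)cc(OCc2ccccc2)c1C=O | intermediate
8 | 2-(benzyloxy)-4-methoxy-6-propylbenzoic acid | CCCc1cc(OC)cc(OCc2ccccc2)c1C(=O)O | intermediate
9 | 4-hydroxy-2-methoxybenzaldehyde | COc1cc(O)ccc1C=O | starting material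
10 | 2-(benzyloxy)-4-methoxy-6-propylbenzoyl chloride | CCCc1cc(OC)cc(OCc2ccccc2)c1C(Cl)=O | intermediate
11 | 4-formyl-3-methoxyphenyl 2-(benzyloxy)-4-methoxy-6-propylbenzoate | CCCc1cc(OC)cc(OCc2ccccc2)c1C(=O)Oc1ccc(C=O)c(OC)c1 | intermediate
12 | 4-{[2-(benzyloxy)-4-methoxy-6-propylbenzoyl]oxy}-2-methoxybenzoic acid | CCCc1cc(OC)cc(OCc2ccccc2)c1C(=O)Oc1ccc(C(=O)O)c(OC)c1 | intermediate
13 | potassium pentyltrifluoroborate | CCCCC[B-](F)(F)F.[K+] | starting material
14 | 4-{[2-(benzyloxy)-4-methoxy-6-propylbenzoyl]oxy}-2-methoxy-6-pentylbenzoic acid | CCCCCc1cc(OC(=O)c2c(OCc3ccccc3)cc(OC)cc2CCC)cc(OC)c1C(=O)O | intermediate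
15 | 4-[(2-hydroxy-4-methoxy-6-propylbenzoyl)oxy]-2-methoxy-6-pentylbenzoic acid (CNP0522224.0) | CCCCCc1cc(OC(=O)c2c(O)cc(OC)cc2CCC)cc(OC)c1C(=O)O | target

## Step count and risk

Total step count: 9. Longest linear sequence: 9 steps (1 to 15); compounds 9 and 13 are purchased and enter in steps 6 and 8.

**Step 8 (key step).** Beta-hydride elimination from the pentyl–palladium intermediate may outrun C–C reductive elimination, so that the chain is lost as an alkene and the acid is returned unalkylated. Silver-promoted protodecarboxylation of the ortho-methoxy benzoic acid at 100 °C may erode the starting acid and, more readily, the doubly ortho-substituted product. Slow palladation would also give the trifluoroborate time to protodeboronate. The fallback buys the pentyl chain already attached to ring B; it sets out from 10 (the chloride made from 8 as in step 6) and comes back to the route at 14. Commercial 5-pentylbenzene-1,3-diol F1 would be formylated under Vilsmeier–Haack conditions (POCl3, DMF; then H2O) to 2,4-dihydroxy-6-pentylbenzaldehyde F2. The 4-hydroxyl of F2 is the only one not locked in a hydrogen bond to the formyl group, so it would be acylated selectively with 10 (Et3N, CH2Cl2, 0 °C) to give 4-formyl-3-hydroxy-5-pentylphenyl 2-(benzyloxy)-4-methoxy-6-propylbenzoate F3. Methylation of the remaining chelated phenol (MeI, K2CO3, acetone, reflux) would give 4-formyl-3-methoxy-5-pentylphenyl 2-(benzyloxy)-4-methoxy-6-propylbenzoate F4. Pinnick oxidation of F4 as in step 7 would deliver 14, and step 9 follows unchanged.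

**Step 2.** Formylation may occur in part at the position between the two methoxy groups, which would erode regiochemical purity and carry a wrong substitution pattern forward if not separated. The fallback introduces the carbon through a halogen; it sets out from 2 and comes back to the route at 4. Bromination of 2 with NBS in MeCN at 0 °C should give 2-bromo-1,5-dimethoxy-3-propylbenzene F5, since bromination of such ethers is strongly para-directed. Bromine–lithium exchange on F5 (n-BuLi, THF, −78 °C) and quenching with DMF would give 4.

**Step 6.** Acyl transfer from a carbonyl flanked by two ortho substituents to a weakly nucleophilic, formyl-deactivated phenoxide may be slow, and HCl formed during chloride generation may cleave the ortho benzyl ether. The fallback makes the ester at the aryl C–O bond instead; it sets out from 8 and comes back to the route at 11. Acid 8 would be coupled with commercial (4-formyl-3-methoxyphenyl)boronic acid F6 in a Chan–Lam-type oxidative esterification (Cu(OTf)2, divalent copper, urea, EtOAc, 60 °C, air), in which the carboxylate oxygen and not the hindered carbonyl carbon is the reacting centre.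

**Step 7.** Ring A may be chlorinated by hypochlorous acid if scavenging is incomplete, or conversion of the biphasic mixture may stall. The fallback brings in ring B at the acid oxidation level with a protecting group that is removed without hydrolysis; it sets out from 10 (made from 8) and comes back to the route at 12. Commercial 4-hydroxy-2-methoxybenzoic acid F7 would be alkylated at the carboxylate only (allyl bromide, KHCO3, DMF) to prop-2-en-1-yl 4-hydroxy-2-methoxybenzoate F8. Acylation of F8 with 10 (Et3N, DMAP, CH2Cl2) would give prop-2-en-1-yl 4-{[2-(benzyloxy)-4-methoxy-6-propylbenzoyl]oxy}-2-methoxybenzoate F9. Allyl transfer from F9 to a hydride donor (Pd(PPh3)4, zerovalent palladium, PhSiH3, CH2Cl2, rt) would release 12 without any nucleophile that could attack the depside ester.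

## Further compounds

F1 | step 8 | 5-pentylbenzene-1,3-diol | CCCCCc1cc(O)cc(O)c1
F2 | step 8 | 2,4-dihydroxy-6-pentylbenzaldehyde | CCCCCc1cc(O)cc(O)c1C=O
F3 | step 8 | 4-formyl-3-hydroxy-5-pentylphenyl 2-(benzyloxy)-4-methoxy-6-propylbenzoate | CCCCCc1cc(OC(=O)c2c(OCc3ccccc3)cc(OC)cc2CCC)cc(O)c1C=O
F4 | step 8 | 4-formyl-3-methoxy-5-pentylphenyl 2-(benzyloxy)-4-methoxy-6-propylbenzoate | CCCCCc1cc(OC(=O)c2c(OCc3ccccc3)cc(OC)cc2CCC)cc(OC)c1C=O
F5 | step 2 | 2-bromo-1,5-dimethoxy-3-propylbenzene | CCCc1cc(OC)cc(OC)c1Br
F6 | step 6 | (4-formyl-3-methoxyphenyl)boronic acid | COc1cc(B(O)O)ccc1C=O
F7 | step 7 | 4-hydroxy-2-methoxybenzoic acid | COc1cc(O)ccc1C(=O)O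
F8 | step 7 | prop-2-en-1-yl 4-hydroxy-2-methoxybenzoate | COc1cc(O)ccc1C(=O)OCC=C
F9 | step 7 | prop-2-en-1-yl 4-{[2-(benzyloxy)-4-methoxy-6-propylbenzoyl]oxy}-2-methoxybenzoate | CCCc1cc(OC)cc(OCc2ccccc2)c1C(=O)Oc1ccc(C(=O)OCC=C)c(OC)c1
A1 | alternative 1 | benzyl oct-2-ynoate | CCCCCC#CC(=O)OCc1ccccc1
A2 | alternative 1 | 1,1-dimethoxy-3-(trimethylsilyloxy)buta-1,3-diene | COC(OC)=CC(=C)O[Si](C)(C)C
A3 | alternative 1 | benzyl 4-hydroxy-2-methoxy-6-pentylbenzoate | CCCCCc1cc(O)cc(OC)c1C(=O)OCc1ccccc1
A4 | alternative 2 | tert-butyl 2-methoxy-6-pentylbenzoate | CCCCCc1cccc(OC)c1C(=O)OC(C)(C)C
A5 | alternative 2 | [4-(tert-butoxycarbonyl)-3-methoxy-5-pentylphenyl]boronic acid | CCCCCc1cc(B(O)O)cc(OC)c1C(=O)OC(C)(C)C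
A6 | alternative 2 | 4-methoxy-2-(methoxymethoxy)-6-propylbenzoic acid | CCCc1cc(OC)cc(OCOC)c1C(=O)O
A7 | alternative 2 | tert-butyl 2-methoxy-4-[4-methoxy-2-(methoxymethoxy)-6-propylbenzoyloxy]-6-pentylbenzoate | CCCCCc1cc(OC(=O)c2c(OCOC)cc(OC)cc2CCC)cc(OC)c1C(=O)OC(C)(C)C
A8 | alternative 3 | 1-bromo-2-iodo-3,5-dimethoxybenzene | COc1cc(Br)c(I)c(OC)c1
A9 | alternative 3 | 3,5-dimethoxybenzyne | COC1=CC(OC)=CC#C1
A10 | alternative 3 | propylmagnesium chloride | CCC[Mg]Cl
A11 | alternative 3 | 2,4-dimethoxy-6-propylbenzoic acid | CCCc1cc(OC)cc(OC)c1C(=O)O
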